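The numbers were chosen freely; the result is computed.

At early times the flask holds G, D and J with no X dissolved, and Z appears as X arrives from Q.

    Q ⇌ X, rate k1*(csat - [X]) (k1 = 0.139 /h, csat = 31 mM)
    G + X + D → D + Z (k2 = 265 /M²/h)
    G ⇌ L (K3 = 0.30, k3 = 0.125 /h)
    D + J ⇌ D.J (K4 = 74.4 /M, k4 = 3.92 /M/h)

G 0.075 M; Q 31 mM (held); D 13 mM; J 29 mM; time 4.0 d

- amount of Z at 4.0 d, in percent of the G charged
- concentration of X in solution at 4.0 d, in percent of saturation

Let f be the fraction of the G charge still present as G or L. G and L relax with a half-life of 0.0533 d, much shorter than the run, so G is taken as 76.9 % of f. J, taken at balance with D, leaves 5.06 mM of D free, 39.0 % of its charge. Transfer from Q closes the gap to saturation with a half-life of 0.208 d, much shorter than the run, so X is taken as steady, which ignores its empty start. Its fraction of saturation is then 1/(1 + βf), where β = 0.557 compares use of X at the full charge with transfer from Q.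

Call the log budget the pseudo-first-order loss of f at saturated X, multiplied by the time: N = 3.07. Separating f gives

−ln f + β(1 − f) = N

Two passes give f = 7.73 %, so Z is 92.3 % and X is 95.9 % of saturation.

Turned round, f = 0.5 at the asked time belongs to N = 0.972. This flask's budget is larger, by a factor of 3.16.

The forecast, lower than this reckoning on both counts, gives 91 % (88 % to 94 %) and 94.5 % (92.5 % to 96 %), holding that dissolution “limits the overall rate”.

The flask gives 91.1 % and 94.3 %. Its f of 8.90 % has spent 2.93 of the budget of 3.07. Read at 25 h, the neighbouring flask holds 40.0 % of its D free and has a budget of 0.800, smaller than 0.972. The same equation gives f = 57.3 %. That flask reads Z at 39.9 %, with 45.6 % of the charge as G and 14.5 % as L.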